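**Strategy.** The isoflavan is disconnected at C3–C1′ and C4–C4a, so that C3 and C4 derive from vinylboronic acid pinacol ester. This exploits the fact that stereocentre C3 bears ring B and is bonded to C4, the methylene attached to C4a of ring A. An enantioselective palladium-catalysed conjunctive coupling lets the ring-B aryl group migrate from boron to C3 while ring A is delivered to C4, and boron remains on C3 as the handle for C2. The precursors are a lithiated MOM-protected 3-prenyl-4-methoxyphenyl unit and a bis-silylated, acetal-masked 3-bromo-2,6-dihydroxy-4-methoxybenzaldehyde. One-carbon homologation, oxidation and Mitsunobu closure of ring C at O1 then complete the chroman.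

Key step: step 7

**Remarks**
- Isoflavan numbering is used: O1, C2, C3, C4, C4a, C5–C8, C8a for rings C and A; C1′–C6′ for ring B. The target is (3R).
- Assumption: both antipodes of MandyPhos are commercial, and the one that delivers the (R)-configured boronate is used. The sense of induction is to be checked by oxidising a sample of the boronate to the 1,2-diarylethanol.
- Ring A is kept as the electrophile, because its aryllithium would be prone to retro-Brook silyl migration.
- Ring A carries silyl ethers and ring B a MOM ether, so that fluoride frees only the ring-A oxygens. Of these only O8a can reach C2, whereas a free ring-B phenol could close a dihydrobenzofuran.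

**Route**

Step 1
Reactants: 1 3-methoxyphenol
Product: 2 1-methoxy-3-(methoxymethoxy)benzene
Conditions: MOMCl, i-Pr2NEt, CH2Cl2, 0 °C → rt
Reagents that add atoms: chloromethyl methyl ether, COCCl
Why: Williamson-type O-alkylation of the phenol with the reactive chloromethyl ether should give the MOM ether, which later directs both lithiations of ring B.

Step 2
Reactants: 2 1-methoxy-3-(methoxymethoxy)benzene; 3 prenyl bromide
Product: 5 1-methoxy-3-(methoxymethoxy)-2-(3-methylbut-2-en-1-yl)benzene, via aryllithium 4 (not isolated)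
Conditions: n-BuLi, THF, 0 °C; then CuBr·SMe2 (10 mol%), 3, −78 °C → rt
Reagents that add atoms: none
Why: Directed ortho-metalation should occur at the carbon flanked by both oxygen donors, and copper-catalysed allylic substitution of prenyl bromide by the aryllithium should give the linear prenyl arene.

Step 3
Reactants: 6 2,4,6-trihydroxybenzaldehyde
Product: 7 2,6-dihydroxy-4-methoxybenzaldehyde
Conditions: Me2SO4 (1.0 equiv), NaHCO3, DMF, rt → 40 °C
Reagents that add atoms: dimethyl sulfate, COS(=O)(=O)OC
Why: Regioselective Williamson O-methylation should favour the 4-hydroxyl, which is the least hindered and the only one that cannot chelate the formyl group, when one equivalent of a hard methylating agent and a weak base are used.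

Step 4
Reactants: 7 2,6-dihydroxy-4-methoxybenzaldehyde
Product: 8 3-bromo-2,6-dihydroxy-4-methoxybenzaldehyde
Conditions: NBS (1.0 equiv), MeCN, −20 → 0 °C
Reagents that add atoms: N-bromosuccinimide, O=C1CCC(=O)N1Br
Why: Electrophilic aromatic bromination should give one monobromide, because the two free ring carbons of 7 are equivalent by symmetry and strongly activated.

Step 5
Reactants: 8 3-bromo-2,6-dihydroxy-4-methoxybenzaldehyde
Product: 9 3-bromo-2,6-bis(tert-butyldimethylsilyloxy)-4-methoxybenzaldehyde
Conditions: TBSOTf, 2,6-lutidine, CH2Cl2, 0 °C → rt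
Reagents that add atoms: tert-butyldimethylsilyl triflate, CC(C)(C)[Si](C)(C)OS(=O)(=O)C(F)(F)F
Why: O-silylation with the highly electrophilic silyl triflate and a non-nucleophilic base should cap both chelated, hindered phenols as ethers that fluoride later removes without touching the MOM ether.

Step 6
Reactants: 9 3-bromo-2,6-bis(tert-butyldimethylsilyloxy)-4-methoxybenzaldehyde
Product: 10 2-[3-bromo-2,6-bis(tert-butyldimethylsilyloxy)-4-methoxyphenyl]-1,3-dioxolane
Conditions: TMSOCH2CH2OTMS, TMSOTf (cat.), CH2Cl2, −78 → −20 °C; pyridine quench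
Reagents that add atoms: 1,2-bis(trimethylsilyloxy)ethane, C[Si](C)(C)OCCO[Si](C)(C)C
Why: Noyori acetalisation under aprotic silyl-triflate catalysis, driven by formation of hexamethyldisiloxane, should mask the formyl group without endangering the aryl silyl ethers, so that it survives the carbenoid and the oxidant of step 8.

Step 7
Reactants: 5 1-methoxy-3-(methoxymethoxy)-2-(3-methylbut-2-en-1-yl)benzene; 11 vinylboronic acid pinacol ester; 10 2-[3-bromo-2,6-bis(tert-butyldimethylsilyloxy)-4-methoxyphenyl]-1,3-dioxolane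
Product: 14 2-[(1R)-2-[2,4-bis(tert-butyldimethylsilyloxy)-3-(1,3-dioxolan-2-yl)-6-methoxyphenyl]-1-[4-methoxy-2-(methoxymethoxy)-3-(3-methylbut-2-en-1-yl)phenyl]ethyl]-4,4,5,5-tetramethyl-1,3,2-dioxaborolane, via ring-B aryllithium 12 (not isolated), via lithium vinylboron ate complex 13 (not isolated)
Conditions: 5 (1.3 equiv), n-BuLi (1.15 equiv), THF, 0 °C; 11 (1.2 equiv), −78 °C → rt; then 10 (1.0 equiv), Pd(OAc)2 (5 mol%), MandyPhos (6 mol%), NaOTf (2.5 equiv), THF, 60 °C
Reagents that add atoms: none
Why: Oxidative addition of 10 to the zerovalent palladium–MandyPhos complex gives an aryl species of divalent palladium whose bromide is taken up by NaOTf; the metal then binds the vinyl group of the four-coordinate boronate 13, the ring-B aryl group shifts from boron to the boron-bearing carbon (C3) anti to palladium while the terminal carbon (C4) becomes bonded to palladium, and reductive elimination forms C4–C4a. The closest known reaction type is the enantioselective palladium-catalysed conjunctive cross-coupling of aryl(vinyl)boron ate complexes with aryl halides in the presence of a triflate salt. No ring is closed in this step. The only new stereocentre, C3, is set by the chiral ferrocenyl bisphosphine on palladium, which selects the face of the vinyl boronate that undergoes the metallate shift. The step needs site-defined lithiation of ring B, secured by the MOM ether as the stronger ortho-director and by keeping 5 in slight excess over n-BuLi so that no butyl ate complex can form, and it needs the metallate shift to outrun direct boron-to-palladium aryl transfer and β-hydride elimination, which the chelating bisphosphine should favour. The position of the C4–C4a bond is fixed because bromine sits on the only kind of free ring carbon of the symmetrical aldehyde 7.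

Step 8
Reactants: 14 the (R)-secondary benzylic pinacol boronate
Product: 17 (2R)-3-[2,4-bis(tert-butyldimethylsilyloxy)-3-(1,3-dioxolan-2-yl)-6-methoxyphenyl]-2-[4-methoxy-2-(methoxymethoxy)-3-(3-methylbut-2-en-1-yl)phenyl]propan-1-ol, via chloromethyl boron ate complex 15 (not isolated), via homologated primary boronate 16 (not isolated)
Conditions: BrCH2Cl, n-BuLi, THF, −78 °C → rt; then NaBO3·4H2O, THF/H2O, rt
Reagents that add atoms: bromochloromethane, ClCBr; sodium perborate, [Na+].[Na+].O[B-]1(O)OO[B-](O)(O)OO1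
Why: In this Matteson homologation chloromethyllithium made in situ adds to boron and the secondary benzylic carbon migrates with retention of configuration, after which mild perborate oxidation of the primary C–B bond should give the alcohol without affecting C3, the aryl silyl ethers or the acetal.

Step 9
Reactants: 17 the bis-silylated primary alcohol
Product: 18 (2R)-3-[3-(1,3-dioxolan-2-yl)-2,4-dihydroxy-6-methoxyphenyl]-2-[4-methoxy-2-(methoxymethoxy)-3-(3-methylbut-2-en-1-yl)phenyl]propan-1-ol
Conditions: TBAF, AcOH (1:1), THF, 0 °C; pH 7 work-up, used promptly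
Reagents that add atoms: none
Why: Fluoride-mediated desilylation under acetic acid buffering should free the C7 and C8a phenols while the MOM ether, the acetal and the prenyl group stay inert.

Step 10
Reactants: 18 the triol
Product: 19 (3R)-8-(1,3-dioxolan-2-yl)-5-methoxy-3-[4-methoxy-2-(methoxymethoxy)-3-(3-methylbut-2-en-1-yl)phenyl]-3,4-dihydro-2H-chromen-7-ol
Conditions: PPh3, DIAD, THF (0.02 M), 0 °C → rt
Reagents that add atoms: none
Why: Intramolecular Mitsunobu etherification should close ring C by 6-exo-tet displacement of the activated C2 alcohol by the C8a phenol, since the C7 phenol cannot reach C2, the ring-B oxygen is still a MOM ether, and C3 is not involved.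

Step 11
Reactants: 19 the protected chroman
Product: 20 (3R)-7-hydroxy-3-[2-hydroxy-4-methoxy-3-(3-methylbut-2-en-1-yl)phenyl]-5-methoxy-3,4-dihydro-2H-chromene-8-carbaldehyde (CNP0321751.1)
Conditions: 2 M aq. HCl, MeOH/THF, rt (→ 40 °C if needed)
Reagents that add atoms: water, O
Why: Acid-catalysed acetal solvolysis should remove the MOM ether and the dioxolane in one operation, because both ionise through oxygen-stabilised cations far faster than the trisubstituted prenyl alkene is protonated, so cyclisation of the prenyl group onto the new phenol should not compete.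

**Compound list**

1 | 3-methoxyphenol | COc1cccc(O)c1 | starting material
2 | 1-methoxy-3-(methoxymethoxy)benzene | COCOc1cccc(OC)c1 | intermediate
3 | prenyl bromide (1-bromo-3-methylbut-2-ene) | CC(C)=CCBr | starting material
4 | [2-methoxy-6-(methoxymethoxy)phenyl]lithium | [Li]c1c(OC)cccc1OCOC | intermediate
5 | 1-methoxy-3-(methoxymethoxy)-2-(3-methylbut-2-en-1-yl)benzene | COCOc1cccc(OC)c1CC=C(C)C | intermediate
6 | 2,4,6-trihydroxybenzaldehyde | O=Cc1c(O)cc(O)cc1O | starting material
7 | 2,6-dihydroxy-4-methoxybenzaldehyde | COc1cc(O)c(C=O)c(O)c1 | intermediate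
8 | 3-bromo-2,6-dihydroxy-4-methoxybenzaldehyde | COc1cc(O)c(C=O)c(O)c1Br | intermediate
9 | 3-bromo-2,6-bis(tert-butyldimethylsilyloxy)-4-methoxybenzaldehyde | COc1cc(O[Si](C)(C)C(C)(C)C)c(C=O)c(O[Si](C)(C)C(C)(C)C)c1Br | intermediate
10 | 2-[3-bromo-2,6-bis(tert-butyldimethylsilyloxy)-4-methoxyphenyl]-1,3-dioxolane | COc1cc(O[Si](C)(C)C(C)(C)C)c(C2OCCO2)c(O[Si](C)(C)C(C)(C)C)c1Br | intermediate
11 | vinylboronic acid pinacol ester | C=CB1OC(C)(C)C(C)(C)O1 | starting material
12 | [4-methoxy-2-(methoxymethoxy)-3-(3-methylbut-2-en-1-yl)phenyl]lithium | [Li]c1ccc(OC)c(CC=C(C)C)c1OCOC | intermediate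
13 | lithium [4-methoxy-2-(methoxymethoxy)-3-(3-methylbut-2-en-1-yl)phenyl](ethenyl)(pinacolato)borate | [Li+].C=C[B-]1(c2ccc(OC)c(CC=C(C)C)c2OCOC)OC(C)(C)C(C)(C)O1 | intermediate
14 | 2-[(1R)-2-[2,4-bis(tert-butyldimethylsilyloxy)-3-(1,3-dioxolan-2-yl)-6-methoxyphenyl]-1-[4-methoxy-2-(methoxymethoxy)-3-(3-methylbut-2-en-1-yl)phenyl]ethyl]-4,4,5,5-tetramethyl-1,3,2-dioxaborolane | COc1ccc([C@@H](Cc2c(O[Si](C)(C)C(C)(C)C)c(C3OCCO3)c(O[Si](C)(C)C(C)(C)C)cc2OC)B2OC(C)(C)C(C)(C)O2)c(OCOC)c1CC=C(C)C | intermediate
15 | lithium (chloromethyl) ate complex of 14, (R) at C3 | [Li+].COc1ccc([C@@H](Cc2c(O[Si](C)(C)C(C)(C)C)c(C3OCCO3)c(O[Si](C)(C)C(C)(C)C)cc2OC)[B-]2(CCl)OC(C)(C)C(C)(C)O2)c(OCOC)c1CC=C(C)C | intermediate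
16 | 2-[(2R)-3-[2,4-bis(tert-butyldimethylsilyloxy)-3-(1,3-dioxolan-2-yl)-6-methoxyphenyl]-2-[4-methoxy-2-(methoxymethoxy)-3-(3-methylbut-2-en-1-yl)phenyl]propyl]-4,4,5,5-tetramethyl-1,3,2-dioxaborolane | COc1ccc([C@@H](Cc2c(O[Si](C)(C)C(C)(C)C)c(C3OCCO3)c(O[Si](C)(C)C(C)(C)C)cc2OC)CB2OC(C)(C)C(C)(C)O2)c(OCOC)c1CC=C(C)C | intermediate
17 | (2R)-3-[2,4-bis(tert-butyldimethylsilyloxy)-3-(1,3-dioxolan-2-yl)-6-methoxyphenyl]-2-[4-methoxy-2-(methoxymethoxy)-3-(3-methylbut-2-en-1-yl)phenyl]propan-1-ol | COc1ccc([C@@H](Cc2c(O[Si](C)(C)C(C)(C)C)c(C3OCCO3)c(O[Si](C)(C)C(C)(C)C)cc2OC)CO)c(OCOC)c1CC=C(C)C | intermediate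
18 | (2R)-3-[3-(1,3-dioxolan-2-yl)-2,4-dihydroxy-6-methoxyphenyl]-2-[4-methoxy-2-(methoxymethoxy)-3-(3-methylbut-2-en-1-yl)phenyl]propan-1-ol | COc1ccc([C@@H](Cc2c(O)c(C3OCCO3)c(O)cc2OC)CO)c(OCOC)c1CC=C(C)C | intermediate
19 | (3R)-8-(1,3-dioxolan-2-yl)-5-methoxy-3-[4-methoxy-2-(methoxymethoxy)-3-(3-methylbut-2-en-1-yl)phenyl]-3,4-dihydro-2H-chromen-7-ol | COc1ccc([C@@H]2COc3c(C4OCCO4)c(O)cc(OC)c3C2)c(OCOC)c1CC=C(C)C | intermediate
20 | (3R)-7-hydroxy-3-[2-hydroxy-4-methoxy-3-(3-methylbut-2-en-1-yl)phenyl]-5-methoxy-3,4-dihydro-2H-chromene-8-carbaldehyde | COc1ccc([C@@H]2COc3c(C=O)c(O)cc(OC)c3C2)c(O)c1CC=C(C)C | target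

**Totals**

Total step count: 11. Longest linear sequence: 9 steps (steps 3–11, from 6). The ring-B branch (steps 1–2) joins at step 7.

**Steps most likely to fail**

Step 7 (conjunctive coupling). The aryl centre of divalent palladium, flanked by OMe and OTBS, may be too crowded to bind the vinyl boronate. Turnover would then stall, or protodebromination and direct aryl transfer would take over, and the higher temperature then required could erode facial selectivity.

Fallback (sets out from 5 and 10, returns at 14): a stoichiometric, reagent-controlled lithiation–borylation replaces the catalytic three-component coupling.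
- Arene 5 is lithiated as in step 7 (12) and quenched with 2-isopropoxy-4,4,5,5-tetramethyl-1,3,2-dioxaborolane to give the ring-B aryl pinacol boronate F1.
- Bromide 10 undergoes Stille vinylation (tributyl(vinyl)stannane, Pd(PPh3)4, toluene, 100 °C) to give the styrene F2.
- Hydroboration with 9-BBN gives the B-alkyl borane F3, which NaBO3·4H2O oxidises to the 2-arylethanol F4.
- N,N-Diisopropylcarbamoyl chloride (Et3N, CH2Cl2, reflux) converts it into the carbamate F5.
- Deprotonation of F5 with s-BuLi/(−)-sparteine (Et2O, −78 °C), which removes the pro-S hydrogen, should give the configurationally stable (S)-α-lithiated carbamate F6.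
- Boronate F1 should add with retention to give the boron ate complex F7. Warming with MgBr2·OEt2 should then trigger anti 1,2-migration of the ring-B aryl group with loss of the carbamate (inversion at carbon), giving 14 with the (R) configuration.

Step 3 (mono-methylation). Methylation may not stop at the 4-hydroxyl: over-alkylation, attack at a 2-hydroxyl or C-methylation of the phloroglucinol nucleus may compete.

Fallback (sets out from 6, returns at 7): exhaustive O-methylation of 6 (excess Me2SO4, K2CO3, acetone, reflux) gives 2,4,6-trimethoxybenzaldehyde F8. Chelation-controlled cleavage of the two methyl ethers ortho to the formyl group with excess AlCl3 (CH2Cl2, reflux) should leave the 4-methoxy group and give 7.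

Step 10 (Mitsunobu closure). The free ortho-hydroxyaryl acetal of 18 may lose its dioxolane or oxidise during handling, and intermolecular etherification at the C7 phenol may compete with ring closure.

Fallback (sets out from 17, returns at 19, bypassing 18): the order of activation and unmasking is reversed. Alcohol 17 is converted into the primary mesylate F9 (MsCl, Et3N, CH2Cl2, 0 °C). TBAF in THF then removes both silyl groups to give the bis-phenoxide mesylate F10, whose C8a phenoxide should displace the mesylate in a 6-exo-tet Williamson closure to give 19.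

**Further compounds**

F1 | step 7 | 2-[4-methoxy-2-(methoxymethoxy)-3-(3-methylbut-2-en-1-yl)phenyl]-4,4,5,5-tetramethyl-1,3,2-dioxaborolane | COc1ccc(B2OC(C)(C)C(C)(C)O2)c(OCOC)c1CC=C(C)C
F2 | step 7 | 2-[3-ethenyl-2,6-bis(tert-butyldimethylsilyloxy)-4-methoxyphenyl]-1,3-dioxolane | COc1cc(O[Si](C)(C)C(C)(C)C)c(C2OCCO2)c(O[Si](C)(C)C(C)(C)C)c1C=C
F3 | step 7 | 9-[2-[2,4-bis(tert-butyldimethylsilyloxy)-3-(1,3-dioxolan-2-yl)-6-methoxyphenyl]ethyl]-9-borabicyclo[3.3.1]nonane | COc1cc(O[Si](C)(C)C(C)(C)C)c(C2OCCO2)c(O[Si](C)(C)C(C)(C)C)c1CCB1C2CCCC1CCC2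
F4 | step 7 | 2-[2,4-bis(tert-butyldimethylsilyloxy)-3-(1,3-dioxolan-2-yl)-6-methoxyphenyl]ethan-1-ol | COc1cc(O[Si](C)(C)C(C)(C)C)c(C2OCCO2)c(O[Si](C)(C)C(C)(C)C)c1CCO
F5 | step 7 | 2-[2,4-bis(tert-butyldimethylsilyloxy)-3-(1,3-dioxolan-2-yl)-6-methoxyphenyl]ethyl N,N-diisopropylcarbamate | COc1cc(O[Si](C)(C)C(C)(C)C)c(C2OCCO2)c(O[Si](C)(C)C(C)(C)C)c1CCOC(=O)N(C(C)C)C(C)C
F6 | step 7 | (1S)-1-lithio-2-[2,4-bis(tert-butyldimethylsilyloxy)-3-(1,3-dioxolan-2-yl)-6-methoxyphenyl]ethyl N,N-diisopropylcarbamate | COc1cc(O[Si](C)(C)C(C)(C)C)c(C2OCCO2)c(O[Si](C)(C)C(C)(C)C)c1C[C@H]([Li])OC(=O)N(C(C)C)C(C)C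
F7 | step 7 | lithium boron ate complex of F6 and F1, (S) at the carbamate carbon | [Li+].COc1cc(O[Si](C)(C)C(C)(C)C)c(C2OCCO2)c(O[Si](C)(C)C(C)(C)C)c1C[C@@H](OC(=O)N(C(C)C)C(C)C)[B-]1(c2ccc(OC)c(CC=C(C)C)c2OCOC)OC(C)(C)C(C)(C)O1
F8 | step 3 | 2,4,6-trimethoxybenzaldehyde | COc1cc(OC)c(C=O)c(OC)c1
F9 | step 10 | (2R)-3-[2,4-bis(tert-butyldimethylsilyloxy)-3-(1,3-dioxolan-2-yl)-6-methoxyphenyl]-2-[4-methoxy-2-(methoxymethoxy)-3-(3-methylbut-2-en-1-yl)phenyl]propyl methanesulfonate | COc1ccc([C@@H](Cc2c(O[Si](C)(C)C(C)(C)C)c(C3OCCO3)c(O[Si](C)(C)C(C)(C)C)cc2OC)COS(C)(=O)=O)c(OCOC)c1CC=C(C)C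
F10 | step 10 | (2R)-3-[3-(1,3-dioxolan-2-yl)-2,4-dihydroxy-6-methoxyphenyl]-2-[4-methoxy-2-(methoxymethoxy)-3-(3-methylbut-2-en-1-yl)phenyl]propyl methanesulfonate (formed as its phenoxide) | COc1ccc([C@@H](Cc2c(O)c(C3OCCO3)c(O)cc2OC)COS(C)(=O)=O)c(OCOC)c1CC=C(C)C
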